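Late in a run the question is where target stops, so I asked that first and asked how fast it got there second.

the same everywhere: substrate 0.029 M; added ligand 0.84 mM

|  | solid reagent | free catalyst | remark | time |
|---|---|---|---|---|
| teal | 0.0203 M | 2.2 mM | run made earlier |  |
| dawn | 0.0203 M | 1.5 mM |  | 10 min |
| autumn | 0.00600 M | 1.5 mM |  | 40 min |

1. which of the two ends with the higher amount of target, in percent of the substrate charged ("neither" if they lie within 2 percentage points) (dawn / autumn / neither)
2. target at the end, in percent of the substrate charged, dawn
3. target at the end, in percent of the substrate charged, autumn

- solid reagent is a solid; its amount is given per volume of the solution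
- at the start none of the solid reagent is in solution
- no earlier run changes the charge of free catalyst; that part of a forecast is a guess

I took the one-to-one case as the zero of my scale, with one solid reagent consumed per target, though this was an assumption. In autumn that gave 20.7%; this ceiling, the charge ratio c(solid reagent)/c(substrate) read as a percentage of the substrate charged, stood at 70.0% in dawn.

teal run (percent of the substrate charged)

| time / min | target / % | substrate / % |
|---|---|---|
| 0.833 | 0 | 96.2 |
| 2.00 | 3.4 | 92.1 |
| 4.00 | 13.6 | 83.8 |
| 6.00 | 19.7 | 74.1 |

(scatter of a reading: 1 percentage point)

I read the teal table downwards. Its first row had 0% target with substrate already at 96.2%, so substrate was leaving before target appeared. From the second row to the last, target climbed at 0.0408 /min of the charge, and that line, run backwards, gave a lag of 1.17 min. Both are readings and carry the scatter. Scaling the slope with catalyst was my guess, and it gave 0.0278 /min.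

Autumn then needed about 8.61 min to reach its ceiling, which is less than its 40 min, so I put autumn at the ceiling. On the same line I estimated dawn at 24.5% after 10 min, below its ceiling, so in this estimate time held dawn back. For autumn, the same line over its own 40 min, capped at its ceiling, gave 20.7%. My reckoning therefore put dawn at 24.5% and autumn at 20.7%, a gap more than the margin of 2 percentage points.

The forecast differed: neither, with 20% for dawn and 19% for autumn. In its words, “The two probably lie within 2 points.”

The flasks gave 29.2% in dawn and 20.6% in autumn, so dawn ended higher. The forecast's dawn figure is what the last teal reading gives when taken over, and my own fell 4.7 points short.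

    solid reagent ⇌ partner, rate k1*(cs1 - [partner]) while solid is left; crystals form when [partner] > cs1 (solubility = 13.0 mM, k = 0.00700 /s)
    substrate + free catalyst ⇌ catalyst intermediate A (K = 27.0 /M, k = 79.0 /M/s)
    free catalyst + added ligand ⇌ idle complex (K = 1100 /M, k = 14.0 /M/s)
    catalyst intermediate D → free catalyst + target (k = 0.150 /s)
    partner + catalyst intermediate A → catalyst intermediate B (k = 5.00 /M/s)
    catalyst intermediate C → catalyst intermediate D (k = 0.150 /s)
    catalyst intermediate B ⇌ by-product + catalyst intermediate C (K = 0.250 M, k = 0.170 /s)

Autumn stood at 20.6% against its ceiling of 20.7%, with solid reagent, the limiting reagent, at 0% of its charge. The neighbouring flask kept autumn's recipe but held 0.017 M of substrate, which raised the ceiling to 35.3%. At 40 min it gave 33.7% target, with 65% of its substrate left.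

(The earlier runs and the new flask are calculated from invented constants, noise included.)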